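**Plan**

1. Retrosynthetic cuts, in order: the nineteen benzylic aryl-ether C–O bonds (global hydrogenolysis); the interflavan bond C4 (ring C)–C8 (ring D); the C3 carbinol C–H of the lower unit (back to a flavan-3-one); the C2–C3 bond of the lower pyran ring F.
2. Lower unit, forward: 2,4,6-trihydroxybenzaldehyde is etherified in three successive Williamson steps (para oxygen first, then each ortho oxygen) with 3,4,5-tris(benzyloxy)benzyl chloride and condensed with Meldrum's acid; ring F then closes between C2 and C3, and the dioxanedione is cut down to the C3 ketone.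
3. Enabling feature: lower-unit C2 is a benzylic methine between O1 and ring E, and it lies 1,5 to the C4 methylene across O1–C8a–C4a of ring D. An ortho "benzyl ether" can therefore hand its hydrogen to C4 as hydride while its carbon becomes C2 and bonds to C3.
4. Upper unit, forward: natural (−)-epigallocatechin (rings A, B, C) is benzylated, oxidised at C4 and galloylated; the halves are joined C4→C8 under TMSOTf and all benzyl-type ethers are removed last.
5. Stereochemistry: upper C2 and C3 come from the chiral pool; upper C4 (R, 4β) from attack anti to the C3 gallate; lower C2 and C3 (R,R, cis) are set together by dynamic kinetic asymmetric hydrogenation of the racemic, C2-labile flavan-3-one.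

Key step: step 7

Remark: the sense of induction of the ruthenium catalyst in step 10 is assigned by analogy with the conversion of racemic 2-substituted cyclohexanones into (1R,2R)-cis-alcohols by the same catalyst; if this ketone responds in the opposite sense, the mirror-image catalyst is used and nothing else changes.

Abbreviations: Bn = benzyl; TBB = 3,4,5-tris(benzyloxy)benzyl; Ar = 3,4,5-tris(benzyloxy)phenyl.

**Route**

Step 1
Reactants: 1 3,4,5-tris(benzyloxy)benzoic acid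
Product: 2 [3,4,5-tris(benzyloxy)phenyl]methanol (TBB-OH)
Conditions: LiAlH4, THF, 0 °C to rt; then H2O
Reagents that add atoms: none
Why: Hydride reduction of a carboxylic acid to the primary alcohol, which leaves aryl benzyl ethers untouched.

Step 2
Reactants: 2 [3,4,5-tris(benzyloxy)phenyl]methanol
Product: 3 1,2,3-tris(benzyloxy)-5-(chloromethyl)benzene (TBB-Cl)
Conditions: SOCl2, cat. DMF, CH2Cl2, 0 °C to rt
Reagents that add atoms: thionyl chloride, O=S(Cl)Cl
Why: Chlorodehydroxylation of a benzylic alcohol through its chlorosulfite should give a storable alkylating agent.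

Step 3
Reactants: 4 2,4,6-trihydroxybenzaldehyde; 3 TBB-Cl (1.0 equiv, added slowly)
Product: 5 2,6-dihydroxy-4-(TBB-oxy)benzaldehyde
Conditions: K2CO3 (1.05 equiv), cat. Bu4NI, DMF, 0 °C to rt, Ar
Reagents that add atoms: none
Why: Williamson etherification under limiting base and halide: the para hydroxyl is the most acidic and the only one not hydrogen-bonded to the formyl group, so the single equivalent of chloride should go to O4, while the formyl group lowers ring nucleophilicity and disfavours C-alkylation.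

Step 4
Reactants: 5 2,6-dihydroxy-4-(TBB-oxy)benzaldehyde; 3 TBB-Cl (1.05 equiv)
Product: 6 2-hydroxy-4,6-bis(TBB-oxy)benzaldehyde
Conditions: K2CO3 (1.2 equiv), cat. Bu4NI, DMF, rt to 40 °C
Reagents that add atoms: none
Why: Second Williamson etherification: the two ortho hydroxyls are equivalent, and once one is alkylated the other is held in a six-membered hydrogen bond to the formyl oxygen, which should stop the reaction at the mono-ortho ether at this temperature.

Step 5
Reactants: 6 2-hydroxy-4,6-bis(TBB-oxy)benzaldehyde; 3 TBB-Cl (1.2 equiv)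
Product: 7 2,4,6-tris(TBB-oxy)benzaldehyde
Conditions: K2CO3 (3 equiv), cat. Bu4NI, DMF, 70 °C
Reagents that add atoms: none
Why: Williamson etherification of the chelated, least reactive hydroxyl, forced by excess base, iodide catalysis and heat, completes the symmetrical tris-ether in which both ortho ethers are the same hydride donor.

Step 6
Reactants: 7 2,4,6-tris(TBB-oxy)benzaldehyde; 8 Meldrum's acid (2,2-dimethyl-1,3-dioxane-4,6-dione)
Product: 9 5-[2,4,6-tris(TBB-oxy)benzylidene]-2,2-dimethyl-1,3-dioxane-4,6-dione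
Conditions: cat. pyrrolidine/AcOH, CH2Cl2/EtOH, rt
Reagents that add atoms: none
Why: Knoevenagel condensation of a non-enolisable aldehyde with the acidic methylene of Meldrum's acid; the two ortho substituents should suppress a second (Michael) addition.

Step 7
Reactants: 9 5-[2,4,6-tris(TBB-oxy)benzylidene]-2,2-dimethyl-1,3-dioxane-4,6-dione
Product: 11 racemic 2',2'-dimethyl-2-[3,4,5-tris(benzyloxy)phenyl]-5,7-bis(TBB-oxy)spiro[chromane-3,5'-[1,3]dioxane]-4',6'-dione, via oxocarbenium–enolate zwitterion 10 (not isolated)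
Conditions: Sc(OTf)3 (10 mol %), 4 Å MS, ClCH2CH2Cl, 60 °C, Ar
Reagents that add atoms: none
Why: Sc(OTf)3 chelates the two dioxanedione carbonyls and lowers the LUMO of the benzylidene, so that one ortho O–CH2Ar hydrogen migrates as hydride in a suprafacial [1,5]-shift across O1–C8a–C4a to the benzylidene carbon, which becomes the C4 methylene and leaves zwitterion 10, an aryloxocarbenium ion at C2 beside a scandium-bound enolate at C3. The two charged carbons then collapse by C-attack of the enolate on the oxocarbenium carbon, which forms the C2–C3 bond and closes pyran ring F in a 6-endo-trig (enol-exo) mode. The closest known reaction type is the Lewis-acid-catalysed hydride shift/cyclisation (internal redox) of ortho-alkoxyaryl alkylidene malonates and related 1,3-dicarbonyl acceptors to chroman-3,3-dicarbonyl compounds, in which benzyl aryl ethers are established hydride donors. C2 is the only new stereocentre (C3 carries the symmetric dioxanedione and is not stereogenic) and is formed racemic on purpose, because it is equilibrated and set in step 10. The step needs the hydride to come from an ortho benzylic ether: the two ortho ethers of 9 are identical, so either gives the same chroman, whereas the para ether and the O-benzyl groups of the outer rings have no 1,5 relation to the acceptor carbon, and O-attack of the enolate would need an eight-membered ring. The twofold ortho substitution twists the benzylidene out of the plane of ring D, which limits its deactivation by the three donor oxygens and holds a benzylic C–H over the acceptor carbon.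

Step 8
Reactants: 11 racemic spiro[chromane-3,5'-[1,3]dioxane]-4',6'-dione
Product: 12 racemic 2-[3,4,5-tris(benzyloxy)phenyl]-5,7-bis(TBB-oxy)chromane-3,3-dicarboxylic acid
Conditions: LiOH, THF/H2O, 40 °C; then 1 M HCl, 0 °C
Reagents that add atoms: water, O (delivered as hydroxide from lithium hydroxide, [Li+].[OH-])
Why: Saponification of a Meldrum's acid derivative opens the doubly activated dioxanedione and releases acetone; cold acidification avoids thermal decarboxylation.

Step 9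
Reactants: 12 racemic chromane-3,3-dicarboxylic acid
Product: 14 racemic 2-[3,4,5-tris(benzyloxy)phenyl]-5,7-bis(TBB-oxy)chroman-3-one, via geminal diacetate 13 (not isolated)
Conditions: Pb(OAc)4 (2.3 equiv), pyridine, benzene, 45 °C, Ar; then K2CO3, MeOH/THF, 0 °C
Reagents that add atoms: lead tetraacetate, CC(=O)O[Pb](OC(C)=O)(OC(C)=O)OC(C)=O
Why: Oxidative bisdecarboxylation of a disubstituted malonic acid exchanges each carboxyl for acetoxy through a lead carboxylate, and methanolysis of the geminal diacetate 13 unveils the C3 ketone, so the malonyl carbons serve as a masked carbonyl.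

Step 10
Reactants: 14 racemic chroman-3-one
Product: 15 (2R,3R)-2-[3,4,5-tris(benzyloxy)phenyl]-5,7-bis(TBB-oxy)chroman-3-ol
Conditions: H2 (8 atm), RuCl2[(S)-binap][(R,R)-dpen] (1 mol %), KOtBu (10 mol %), i-PrOH/toluene, 25 °C, degassed
Reagents that add atoms: none
Why: Noyori asymmetric hydrogenation under dynamic kinetic resolution: C2, flanked by the ketone, O1 and ring E, epimerises quickly under KOtBu, and the catalyst reduces one enantiomer faster with hydride delivery to C3 anti to the pseudo-equatorial aryl group, so the racemate should converge on the 2,3-cis (2R,3R) alcohol.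

Step 11
Reactants: 16 (−)-epigallocatechin
Product: 17 5,7,3',4',5'-penta-O-benzyl-(−)-epigallocatechin
Conditions: BnBr (5.5 equiv), K2CO3, DMF, 0 °C to rt, Ar
Reagents that add atoms: benzyl bromide, BrCc1ccccc1
Why: Williamson benzylation of the five phenols, which are far more acidic than the secondary C3 alcohol, should leave that hydroxyl free and the stereocentres untouched.

Step 12
Reactants: 17 penta-O-benzyl-(−)-epigallocatechin
Product: 18 (2R,3R,4S)-5,7-bis(benzyloxy)-4-(2-ethoxyethoxy)-2-[3,4,5-tris(benzyloxy)phenyl]chroman-3-ol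
Conditions: DDQ (2 equiv), 2-ethoxyethanol (5 equiv), CH2Cl2, rt
Reagents that add atoms: 2-ethoxyethanol, CCOCCO
Why: DDQ abstracts hydride from C4, benzylic to electron-rich ring A (oxidative benzylic C–H functionalisation), and the cation is trapped by the alcohol anti to the C3 hydroxyl to give the 4β ether.

Step 13
Reactants: 18 4-(2-ethoxyethoxy) alcohol; 1 3,4,5-tris(benzyloxy)benzoic acid
Product: 19 (2R,3R,4S)-5,7-bis(benzyloxy)-4-(2-ethoxyethoxy)-2-[3,4,5-tris(benzyloxy)phenyl]chroman-3-yl 3,4,5-tris(benzyloxy)benzoate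
Conditions: DCC, DMAP, CH2Cl2, rt
Reagents that add atoms: none
Why: Steglich esterification acylates the hindered C3 hydroxyl under neutral conditions that do not disturb the acid-labile C4 ether.

Step 14
Reactants: 19 galloylated C4 ether; 15 (2R,3R)-chroman-3-ol (2 equiv, excess recoverable)
Product: 21 fully protected dimer (upper unit of 19 bonded through C4 to C8 of 15, 4R), via C4 benzylic cation 20 (not isolated)
Conditions: TMSOTf (cat.), CH2Cl2, −78 °C; then Et3N
Reagents that add atoms: none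
Why: SN1 Friedel–Crafts alkylation: TMSOTf ionises the C4 ether to cation 20, which C8 of ring D of 15 attacks anti to the C3 gallate (with possible acyloxonium participation) to set the 3,4-trans (4R, 4β) bond, while C6 is flanked by two bulky ethers and the free C3 hydroxyl is the poorer nucleophile at −78 °C.

Step 15
Reactants: 21 fully protected dimer
Product: 22 epigallocatechin 3-O-gallate-(4β→8)-epigallocatechin (target)
Conditions: H2 (1 atm), Pd(OH)2/C, THF/MeOH/H2O, rt; filtration under Ar, Sephadex LH-20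
Reagents that add atoms: none
Why: Hydrogenolysis cleaves all seventeen benzyl ethers and both TBB aryl ethers (the latter leave as 5-methylbenzene-1,2,3-triol), while the gallate ester, the interflavan C–C bond and all stereocentres are inert to these neutral conditions.

**Compound list**

1 | 3,4,5-tris(benzyloxy)benzoic acid | O=C(O)c1cc(OCc2ccccc2)c(OCc2ccccc2)c(OCc2ccccc2)c1 | starting material
2 | [3,4,5-tris(benzyloxy)phenyl]methanol (TBB-OH) | OCc1cc(OCc2ccccc2)c(OCc2ccccc2)c(OCc2ccccc2)c1 | intermediate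
3 | 1,2,3-tris(benzyloxy)-5-(chloromethyl)benzene (TBB-Cl) | ClCc1cc(OCc2ccccc2)c(OCc2ccccc2)c(OCc2ccccc2)c1 | intermediate
4 | 2,4,6-trihydroxybenzaldehyde | O=Cc1c(O)cc(O)cc1O | starting material
5 | 2,6-dihydroxy-4-(TBB-oxy)benzaldehyde | O=Cc1c(O)cc(OCc2cc(OCc3ccccc3)c(OCc3ccccc3)c(OCc3ccccc3)c2)cc1O | intermediate
6 | 2-hydroxy-4,6-bis(TBB-oxy)benzaldehyde | O=Cc1c(O)cc(OCc2cc(OCc3ccccc3)c(OCc3ccccc3)c(OCc3ccccc3)c2)cc1OCc1cc(OCc2ccccc2)c(OCc2ccccc2)c(OCc2ccccc2)c1 | intermediate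
7 | 2,4,6-tris(TBB-oxy)benzaldehyde | O=Cc1c(OCc2cc(OCc3ccccc3)c(OCc3ccccc3)c(OCc3ccccc3)c2)cc(OCc2cc(OCc3ccccc3)c(OCc3ccccc3)c(OCc3ccccc3)c2)cc1OCc1cc(OCc2ccccc2)c(OCc2ccccc2)c(OCc2ccccc2)c1 | intermediate
8 | Meldrum's acid (2,2-dimethyl-1,3-dioxane-4,6-dione) | CC1(C)OC(=O)CC(=O)O1 | starting material
9 | 5-[2,4,6-tris(TBB-oxy)benzylidene]-2,2-dimethyl-1,3-dioxane-4,6-dione | CC1(C)OC(=O)C(=Cc2c(OCc3cc(OCc4ccccc4)c(OCc4ccccc4)c(OCc4ccccc4)c3)cc(OCc3cc(OCc4ccccc4)c(OCc4ccccc4)c(OCc4ccccc4)c3)cc2OCc2cc(OCc3ccccc3)c(OCc3ccccc3)c(OCc3ccccc3)c2)C(=O)O1 | intermediate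
10 | oxocarbenium–enolate zwitterion (C2 aryloxocarbenium, C3 dioxanedione enolate, C4 methylene; not isolated) | CC1(C)OC(=O)C(Cc2c(OCc3cc(OCc4ccccc4)c(OCc4ccccc4)c(OCc4ccccc4)c3)cc(OCc3cc(OCc4ccccc4)c(OCc4ccccc4)c(OCc4ccccc4)c3)cc2[O+]=Cc2cc(OCc3ccccc3)c(OCc3ccccc3)c(OCc3ccccc3)c2)=C([O-])O1 | intermediate
11 | racemic 2',2'-dimethyl-2-[3,4,5-tris(benzyloxy)phenyl]-5,7-bis(TBB-oxy)spiro[chromane-3,5'-[1,3]dioxane]-4',6'-dione | CC1(C)OC(=O)C2(Cc3c(OCc4cc(OCc5ccccc5)c(OCc5ccccc5)c(OCc5ccccc5)c4)cc(OCc4cc(OCc5ccccc5)c(OCc5ccccc5)c(OCc5ccccc5)c4)cc3OC2c2cc(OCc3ccccc3)c(OCc3ccccc3)c(OCc3ccccc3)c2)C(=O)O1 | intermediate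
12 | racemic 2-[3,4,5-tris(benzyloxy)phenyl]-5,7-bis(TBB-oxy)chromane-3,3-dicarboxylic acid | OC(=O)C1(C(=O)O)Cc2c(OCc3cc(OCc4ccccc4)c(OCc4ccccc4)c(OCc4ccccc4)c3)cc(OCc3cc(OCc4ccccc4)c(OCc4ccccc4)c(OCc4ccccc4)c3)cc2OC1c1cc(OCc2ccccc2)c(OCc2ccccc2)c(OCc2ccccc2)c1 | intermediate
13 | racemic 3,3-diacetoxy-2-[3,4,5-tris(benzyloxy)phenyl]-5,7-bis(TBB-oxy)chromane (geminal diacetate; not isolated) | CC(=O)OC1(OC(C)=O)Cc2c(OCc3cc(OCc4ccccc4)c(OCc4ccccc4)c(OCc4ccccc4)c3)cc(OCc3cc(OCc4ccccc4)c(OCc4ccccc4)c(OCc4ccccc4)c3)cc2OC1c1cc(OCc2ccccc2)c(OCc2ccccc2)c(OCc2ccccc2)c1 | intermediate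
14 | racemic 2-[3,4,5-tris(benzyloxy)phenyl]-5,7-bis(TBB-oxy)chroman-3-one | O=C1Cc2c(OCc3cc(OCc4ccccc4)c(OCc4ccccc4)c(OCc4ccccc4)c3)cc(OCc3cc(OCc4ccccc4)c(OCc4ccccc4)c(OCc4ccccc4)c3)cc2OC1c1cc(OCc2ccccc2)c(OCc2ccccc2)c(OCc2ccccc2)c1 | intermediate
15 | (2R,3R)-2-[3,4,5-tris(benzyloxy)phenyl]-5,7-bis(TBB-oxy)chroman-3-ol | O[C@@H]1Cc2c(OCc3cc(OCc4ccccc4)c(OCc4ccccc4)c(OCc4ccccc4)c3)cc(OCc3cc(OCc4ccccc4)c(OCc4ccccc4)c(OCc4ccccc4)c3)cc2O[C@@H]1c1cc(OCc2ccccc2)c(OCc2ccccc2)c(OCc2ccccc2)c1 | intermediate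
16 | (−)-epigallocatechin, (2R,3R) | O[C@@H]1Cc2c(O)cc(O)cc2O[C@@H]1c1cc(O)c(O)c(O)c1 | starting material
17 | 5,7,3',4',5'-penta-O-benzyl-(−)-epigallocatechin | O[C@@H]1Cc2c(OCc3ccccc3)cc(OCc3ccccc3)cc2O[C@@H]1c1cc(OCc2ccccc2)c(OCc2ccccc2)c(OCc2ccccc2)c1 | intermediate
18 | (2R,3R,4S)-5,7-bis(benzyloxy)-4-(2-ethoxyethoxy)-2-[3,4,5-tris(benzyloxy)phenyl]chroman-3-ol | O[C@@H]1[C@@H](OCCOCC)c2c(OCc3ccccc3)cc(OCc3ccccc3)cc2O[C@@H]1c1cc(OCc2ccccc2)c(OCc2ccccc2)c(OCc2ccccc2)c1 | intermediate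
19 | (2R,3R,4S)-5,7-bis(benzyloxy)-4-(2-ethoxyethoxy)-2-[3,4,5-tris(benzyloxy)phenyl]chroman-3-yl 3,4,5-tris(benzyloxy)benzoate | O=C(O[C@@H]1[C@@H](OCCOCC)c2c(OCc3ccccc3)cc(OCc3ccccc3)cc2O[C@@H]1c1cc(OCc2ccccc2)c(OCc2ccccc2)c(OCc2ccccc2)c1)c1cc(OCc2ccccc2)c(OCc2ccccc2)c(OCc2ccccc2)c1 | intermediate
20 | C4 benzylic cation of the galloylated upper unit (not isolated) | O=C(O[C@@H]1[CH+]c2c(OCc3ccccc3)cc(OCc3ccccc3)cc2O[C@@H]1c1cc(OCc2ccccc2)c(OCc2ccccc2)c(OCc2ccccc2)c1)c1cc(OCc2ccccc2)c(OCc2ccccc2)c(OCc2ccccc2)c1 | intermediate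
21 | fully protected dimer: upper unit (2R,3R,4R) carrying eight benzyl ethers and the C3 gallate, bonded C4→C8 to lower unit 15 | O=C(O[C@@H]1[C@@H](c2c(OCc4cc(OCc5ccccc5)c(OCc5ccccc5)c(OCc5ccccc5)c4)cc(OCc4cc(OCc5ccccc5)c(OCc5ccccc5)c(OCc5ccccc5)c4)c3c2O[C@H](c2cc(OCc4ccccc4)c(OCc4ccccc4)c(OCc4ccccc4)c2)[C@H](O)C3)c2c(OCc3ccccc3)cc(OCc3ccccc3)cc2O[C@@H]1c1cc(OCc2ccccc2)c(OCc2ccccc2)c(OCc2ccccc2)c1)c1cc(OCc2ccccc2)c(OCc2ccccc2)c(OCc2ccccc2)c1 | intermediate
22 | epigallocatechin 3-O-gallate-(4β→8)-epigallocatechin (CNP0194932.2) | O=C(O[C@@H]1[C@@H](c2c(O)cc(O)c3c2O[C@H](c2cc(O)c(O)c(O)c2)[C@H](O)C3)c2c(O)cc(O)cc2O[C@@H]1c1cc(O)c(O)c(O)c1)c1cc(O)c(O)c(O)c1 | target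

**Totals**

Total step count: 15. Longest linear sequence: 12 steps (steps 1–10, 14, 15).

**Steps most likely to fail, with fallbacks**

Step 7. The hydride shift may be too slow, because the three donor oxygens of ring D deactivate the benzylidene and an aryl-ether oxygen stabilises the oxocarbenium ion less than an alkyl-ether oxygen. Lewis-acid-promoted loss of benzyl-type ethers, retro-Knoevenagel cleavage, or Friedel–Crafts acylation of ring E by the dioxanedione could then outrun ring closure. The fallback sets out from 7 and comes back at 14, in place of steps 6 to 9. A Wittig reaction of 7 with (triphenylphosphoranylidene)acetaldehyde (toluene, 80 °C) would give (E)-3-[2,4,6-tris(TBB-oxy)phenyl]prop-2-enal F1. Its iminium ion, formed with catalytic pyrrolidine and trifluoroacetic acid (ClCH2CH2Cl, 60 °C, no metal Lewis acid), is a cationic hydride acceptor without an acylating group. The same [1,5]-hydride shift, followed by C2–C3 closure through the enamine, should give racemic 2-[3,4,5-tris(benzyloxy)phenyl]-5,7-bis(TBB-oxy)chromane-3-carbaldehyde F2; hydride shift/cyclisation of enals with ether C–H donors under iminium or BF3·OEt2 activation is a known reaction type. Aerobic copper-catalysed deformylation of this α-branched aldehyde (Cu(OAc)2, 2,2'-bipyridine, DABCO, O2, DMF, 40 °C) removes the formyl carbon as formic acid and gives ketone 14 directly.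

Step 9. After the first decarboxylation the lead-bound intermediate may eliminate toward C4 to a chrom-3-ene acid instead of transferring acetate, or the oxidant may attack the electron-rich rings. The fallback sets out from 12 and comes back at 14. Heating 12 in pyridine (90 °C) should remove one carboxyl and give racemic 2-[3,4,5-tris(benzyloxy)phenyl]-5,7-bis(TBB-oxy)chromane-3-carboxylic acid F3. Coupling with 1-hydroxypyridine-2(1H)-thione (DCC, CH2Cl2, dark) would give the 2-thioxopyridin-1(2H)-yl (Barton) ester F4, which is not isolated. Barton decarboxylative hydroxylation (O2, t-BuSH, visible light; then P(OMe)3) should give 2-[3,4,5-tris(benzyloxy)phenyl]-5,7-bis(TBB-oxy)chroman-3-ol F5 as a mixture of cis and trans racemates. Dess–Martin periodinane (CH2Cl2, rt) oxidises either isomer to ketone 14.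

Step 10. The catalyst may discriminate poorly between the carbonyl faces, since no aryl group sits directly on the carbonyl, or the enolate may degrade under base before it is hydrogenated. The fallback sets out from 14 and comes back at 15. Reduction with LiBH(s-Bu)3 (THF, −78 °C), which attacks anti to the C2 aryl group, should give the racemic cis-alcohol, rac-(2R,3R)-2-[3,4,5-tris(benzyloxy)phenyl]-5,7-bis(TBB-oxy)chroman-3-ol F6. Esterification with (S)-2-methoxy-2-phenylacetic acid (DCC, DMAP, CH2Cl2) gives two diastereomeric esters, (2R,3R)-2-[3,4,5-tris(benzyloxy)phenyl]-5,7-bis(TBB-oxy)chroman-3-yl (S)-2-methoxy-2-phenylacetate F7 and (2S,3S)-2-[3,4,5-tris(benzyloxy)phenyl]-5,7-bis(TBB-oxy)chroman-3-yl (S)-2-methoxy-2-phenylacetate F8, which chromatography should separate. Saponification of F7 (LiOH, THF/MeOH/H2O, rt) returns 15.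

**Further compounds**

F1 | step 7 | (E)-3-[2,4,6-tris(TBB-oxy)phenyl]prop-2-enal | O=C/C=C/c1c(OCc2cc(OCc3ccccc3)c(OCc3ccccc3)c(OCc3ccccc3)c2)cc(OCc2cc(OCc3ccccc3)c(OCc3ccccc3)c(OCc3ccccc3)c2)cc1OCc1cc(OCc2ccccc2)c(OCc2ccccc2)c(OCc2ccccc2)c1
F2 | step 7 | racemic 2-[3,4,5-tris(benzyloxy)phenyl]-5,7-bis(TBB-oxy)chromane-3-carbaldehyde (cis/trans mixture) | O=CC1Cc2c(OCc3cc(OCc4ccccc4)c(OCc4ccccc4)c(OCc4ccccc4)c3)cc(OCc3cc(OCc4ccccc4)c(OCc4ccccc4)c(OCc4ccccc4)c3)cc2OC1c1cc(OCc2ccccc2)c(OCc2ccccc2)c(OCc2ccccc2)c1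
F3 | step 9 | racemic 2-[3,4,5-tris(benzyloxy)phenyl]-5,7-bis(TBB-oxy)chromane-3-carboxylic acid | OC(=O)C1Cc2c(OCc3cc(OCc4ccccc4)c(OCc4ccccc4)c(OCc4ccccc4)c3)cc(OCc3cc(OCc4ccccc4)c(OCc4ccccc4)c(OCc4ccccc4)c3)cc2OC1c1cc(OCc2ccccc2)c(OCc2ccccc2)c(OCc2ccccc2)c1
F4 | step 9 | 2-thioxopyridin-1(2H)-yl (Barton) ester of F3 (not isolated) | S=C1C=CC=CN1OC(=O)C1Cc2c(OCc3cc(OCc4ccccc4)c(OCc4ccccc4)c(OCc4ccccc4)c3)cc(OCc3cc(OCc4ccccc4)c(OCc4ccccc4)c(OCc4ccccc4)c3)cc2OC1c1cc(OCc2ccccc2)c(OCc2ccccc2)c(OCc2ccccc2)c1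
F5 | step 9 | 2-[3,4,5-tris(benzyloxy)phenyl]-5,7-bis(TBB-oxy)chroman-3-ol (cis and trans racemates) | OC1Cc2c(OCc3cc(OCc4ccccc4)c(OCc4ccccc4)c(OCc4ccccc4)c3)cc(OCc3cc(OCc4ccccc4)c(OCc4ccccc4)c(OCc4ccccc4)c3)cc2OC1c1cc(OCc2ccccc2)c(OCc2ccccc2)c(OCc2ccccc2)c1
F6 | step 10 | rac-(2R,3R)-2-[3,4,5-tris(benzyloxy)phenyl]-5,7-bis(TBB-oxy)chroman-3-ol (cis racemate, both enantiomers written) | O[C@@H]1Cc2c(OCc3cc(OCc4ccccc4)c(OCc4ccccc4)c(OCc4ccccc4)c3)cc(OCc3cc(OCc4ccccc4)c(OCc4ccccc4)c(OCc4ccccc4)c3)cc2O[C@@H]1c1cc(OCc2ccccc2)c(OCc2ccccc2)c(OCc2ccccc2)c1.O[C@H]1Cc2c(OCc3cc(OCc4ccccc4)c(OCc4ccccc4)c(OCc4ccccc4)c3)cc(OCc3cc(OCc4ccccc4)c(OCc4ccccc4)c(OCc4ccccc4)c3)cc2O[C@H]1c1cc(OCc2ccccc2)c(OCc2ccccc2)c(OCc2ccccc2)c1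
F7 | step 10 | (2R,3R)-2-[3,4,5-tris(benzyloxy)phenyl]-5,7-bis(TBB-oxy)chroman-3-yl (S)-2-methoxy-2-phenylacetate | CO[C@H](C(=O)O[C@@H]1Cc2c(OCc3cc(OCc4ccccc4)c(OCc4ccccc4)c(OCc4ccccc4)c3)cc(OCc3cc(OCc4ccccc4)c(OCc4ccccc4)c(OCc4ccccc4)c3)cc2O[C@@H]1c1cc(OCc2ccccc2)c(OCc2ccccc2)c(OCc2ccccc2)c1)c1ccccc1
F8 | step 10 | (2S,3S)-2-[3,4,5-tris(benzyloxy)phenyl]-5,7-bis(TBB-oxy)chroman-3-yl (S)-2-methoxy-2-phenylacetate | CO[C@H](C(=O)O[C@H]1Cc2c(OCc3cc(OCc4ccccc4)c(OCc4ccccc4)c(OCc4ccccc4)c3)cc(OCc3cc(OCc4ccccc4)c(OCc4ccccc4)c(OCc4ccccc4)c3)cc2O[C@H]1c1cc(OCc2ccccc2)c(OCc2ccccc2)c(OCc2ccccc2)c1)c1ccccc1
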